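**Plan**
- Benzofuran numbering is used (O1, C2, C3, C3a, C7a; side chain on C5). The retrosynthesis first removes the enal (from an allylic alcohol), the C5 side-chain ester (from an aryl methyl ketone) and the C3 isovalerate, then cuts the dihydrofuran ring at O1–C7a and C2–C3 together.
- Enabling feature: C7a is para to the C5 acyl carbon and C3 is a benzylic carbinol carbon ortho to it. 5-Acetyl-2-fluorobenzaldehyde is therefore a C3/C7a 1,3-dielectrophile that can take up a C2/O1 1,2-dinucleophile.
- The dinucleophile is a γ-siloxyallylboronic ester made from symmetrical 2-methylenepropane-1,3-diol; its second CH2O arm becomes the formyl group.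
- Forward: allyl transfer builds C2–C3, a silyl shift from O1 to the C3 oxygen frees O1, and O1 closes the five-membered ring onto the benzene ring by SNAr. The route then continues with C3 acylation, ketone reduction, side-chain acylation, desilylation and oxidation.
- Stereochemistry: C3 from the chiral phosphoric acid (Si-face allyl transfer); C2 from the chair transition state (syn, hence 2,3-cis); the side-chain carbinol from Noyori transfer hydrogenation; the acid centre from (R)-2-methylbutanoic acid.
- Helpers: fluorine (leaving group), the acetyl group (activates C7a, later the carbinol), two silyl groups (one relays; both are removed in step 5 and the primary one is put back in step 6 so that C3 alone is acylated).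

Key step: step 4

Assumption: the facial preference of TRIP with boronate 4 is taken to be the one established for allyl- and (Z)-crotylboronic pinacol esters with aryl aldehydes.

**Step 1**
Reactants: 1 2-methylenepropane-1,3-diol
Product: 2 2-methylene-1,3-bis(tert-butyldimethylsilyloxy)propane
Conditions: TBSCl (2.2 equiv), imidazole, DMF, 0 °C to rt
Reagents that add atoms: tert-butyldimethylsilyl chloride, CC(C)(C)[Si](C)(C)Cl
Why: Silyl ether formation on both primary allylic hydroxyls with imidazole as base should be clean and creates no stereocenter.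

**Step 2**
Reactants: 2 2-methylene-1,3-bis(tert-butyldimethylsilyloxy)propane
Product: 4 2-[(2E)-3-(tert-butyldimethylsilyloxy)-2-[(tert-butyldimethylsilyloxy)methyl]prop-2-en-1-yl]-4,4,5,5-tetramethyl-1,3,2-dioxaborolane (enol siloxy group cis to CH2B), via allyllithium 3 (not isolated)
Conditions: s-BuLi, THF, −78 °C; then 2-isopropoxy-4,4,5,5-tetramethyl-1,3,2-dioxaborolane, −78 °C to rt
Reagents that add atoms: 2-isopropoxy-4,4,5,5-tetramethyl-1,3,2-dioxaborolane, CC(C)OB1OC(C)(C)C(C)(C)O1
Why: Allylic deprotonation next to oxygen should give the oxygen-chelated allyllithium 3 with the siloxy group cis to the CH2Li terminus, and borylation at that unsubstituted terminus (lithiation–borylation, the standard entry to γ-alkoxyallylboronic esters) should fix this geometry; the two CH2O arms of 2 are equivalent, so there is no regiochemical question.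

**Step 3**
Reactants: 5 5-bromo-2-fluorobenzaldehyde
Product: 7 5-acetyl-2-fluorobenzaldehyde, via enol ether 6 (not isolated)
Conditions: tributyl(1-ethoxyvinyl)stannane, PdCl2(PPh3)2 (3 mol %), toluene, 100 °C; then 1 M HCl, THF, rt
Reagents that add atoms: tributyl(1-ethoxyvinyl)stannane, CCCC[Sn](CCCC)(CCCC)C(=C)OCC; water, O
Why: Stille coupling of the aryl bromide with the 1-ethoxyvinyl stannane (an acetyl anion equivalent) should leave the aldehyde and the C–F bond untouched, and mild acid hydrolysis of enol ether 6 should give the methyl ketone.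

**Step 4**
Reactants: 7 5-acetyl-2-fluorobenzaldehyde; 4 γ-siloxyallylboronic pinacol ester
Product: 11 1-[(2R,3R)-3-(tert-butyldimethylsilyloxy)-2-[3-(tert-butyldimethylsilyloxy)prop-1-en-2-yl]-2,3-dihydro-1-benzofuran-5-yl]ethanone, via borate ester 8 (not isolated), via C3 alkoxide 9 (not isolated), via O1 alkoxide 10 (not isolated)
Conditions: (S)-TRIP (5 mol %), 4 Å MS, toluene, −30 °C; then KOtBu (2.2 equiv, 1 M in THF), −30 to 0 °C
Reagents that add atoms: none
Why: Proposed new method: the acid-bound boronate 4 transfers its oxygen-bearing γ-carbon to the formyl carbon of 7 through a closed chair transition state (C2–C3 bond, borate 8); KOtBu then frees the C3 alkoxide 9, which pulls the silyl group from O1 over a five-membered silicate (1,4 O-to-O silyl shift) to give alkoxide 10, and this closes the ring by addition–elimination at the fluorine-bearing C7a (O1–C7a bond). The closest known reaction types are the phosphoric-acid-catalysed allylboration of aryl aldehydes with γ-substituted allylboronic esters, base-induced silyl migration between vicinal oxygens, and intramolecular SNAr of 2-(2-fluoroaryl)ethanol alkoxides to 2,3-dihydrobenzofurans; their union in one flask is what is new. The only ring closed is the five-membered ring O1–C2–C3–C3a–C7a, by a 5-exo attack of O1 on C7a with the negative charge taken up by the para acetyl group. C3 (R) is set by the catalyst: the (R)-acid directs allyl transfer to the Re face of aryl aldehydes, so the (S)-acid is chosen for the Si-face attack needed here; C2 (R) follows through the chair, in which the siloxy group cis to CH2B sits axial and gives the syn, later cis, relationship. The step needs aldehyde-over-ketone selectivity, which the mild boronate should secure, and O1-selective arylation, which is secured because the C3 oxygen could only form a four-membered ring and the primary oxygen keeps its silyl group and would need a seven-membered ring.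

**Step 5**
Reactants: 11 bis-silyl ether
Product: 12 1-[(2R,3R)-3-hydroxy-2-(3-hydroxyprop-1-en-2-yl)-2,3-dihydro-1-benzofuran-5-yl]ethanone
Conditions: TBAF (3 equiv), AcOH (3 equiv), THF, 0 °C to rt
Reagents that add atoms: none
Why: Fluoride-mediated desilylation of both silyl ethers, buffered with acetic acid so that no free alkoxide persists, should leave C2 and C3 untouched.

**Step 6**
Reactants: 12 diol
Product: 13 1-[(2R,3R)-2-[3-(tert-butyldimethylsilyloxy)prop-1-en-2-yl]-3-hydroxy-2,3-dihydro-1-benzofuran-5-yl]ethanone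
Conditions: TBSCl (1.05 equiv), imidazole, CH2Cl2, −20 to 0 °C
Reagents that add atoms: tert-butyldimethylsilyl chloride, CC(C)(C)[Si](C)(C)Cl
Why: Kinetically selective silyl ether formation at the unhindered primary allylic hydroxyl, over the secondary benzylic hydroxyl flanked by the cis C2 substituent, should leave O3 free.

**Step 7**
Reactants: 13 secondary alcohol
Product: 14 (2R,3R)-5-acetyl-2-[3-(tert-butyldimethylsilyloxy)prop-1-en-2-yl]-2,3-dihydro-1-benzofuran-3-yl 3-methylbutanoate
Conditions: 3-methylbutanoyl chloride, pyridine, DMAP (cat.), CH2Cl2, 0 °C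
Reagents that add atoms: 3-methylbutanoyl chloride, CC(C)CC(=O)Cl
Why: DMAP-catalysed acylation of the benzylic alcohol (nucleophilic acyl substitution) keeps the C3 configuration because the C3–O bond is not broken, and the mild base cannot remove the non-acidic C2–H.

**Step 8**
Reactants: 14 aryl methyl ketone
Product: 15 (2R,3R)-2-[3-(tert-butyldimethylsilyloxy)prop-1-en-2-yl]-5-[(1R)-1-hydroxyethyl]-2,3-dihydro-1-benzofuran-3-yl 3-methylbutanoate
Conditions: RuCl(p-cymene)[(R,R)-TsDPEN] (1 mol %), HCO2H/Et3N (5:2), CH2Cl2, 30 °C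
Reagents that add atoms: none
Why: Noyori asymmetric transfer hydrogenation with the (R,R)-TsDPEN catalyst should give the (R)-1-arylethanol under catalyst control, while the isolated 1,1-disubstituted alkene, the ester and the silyl ether are inert to the ruthenium hydride.

**Step 9**
Reactants: 15 (R)-carbinol; 16 (R)-2-methylbutanoic acid
Product: 17 (1R)-1-[(2R,3R)-2-[3-(tert-butyldimethylsilyloxy)prop-1-en-2-yl]-3-(3-methylbutanoyloxy)-2,3-dihydro-1-benzofuran-5-yl]ethyl (2R)-2-methylbutanoate
Conditions: EDC·HCl, DMAP (0.2 equiv), CH2Cl2, 0 °C to rt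
Reagents that add atoms: none
Why: Steglich esterification acylates the carbinol with retention because its C–O bond is not broken, and the α-center of the acid should survive because no ketene-forming base is present.

**Step 10**
Reactants: 17 silyl ether
Product: 18 (1R)-1-[(2R,3R)-2-(3-hydroxyprop-1-en-2-yl)-3-(3-methylbutanoyloxy)-2,3-dihydro-1-benzofuran-5-yl]ethyl (2R)-2-methylbutanoate
Conditions: HF·pyridine, pyridine, THF, 0 °C to rt
Reagents that add atoms: none
Why: Buffered desilylation of the primary silyl ether should not hydrolyse either ester, and acyl shift from O3 to the new hydroxyl would need a seven-membered transition state.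

**Step 11**
Reactants: 18 allylic alcohol
Product: 19 (1R)-1-[(2R,3R)-3-(3-methylbutanoyloxy)-2-(3-oxoprop-1-en-2-yl)-2,3-dihydro-1-benzofuran-5-yl]ethyl (2R)-2-methylbutanoate
Conditions: MnO2 (activated, 15 equiv), CH2Cl2, rt
Reagents that add atoms: none
Why: MnO2 oxidation of the 2-substituted prop-2-en-1-ol to the 2-substituted acrolein runs under neutral heterogeneous conditions, so the base-sensitive 3-acyloxy-2,3-dihydrobenzofuran should survive and no stereocenter is touched.

**Compound list**
1 | 2-methylenepropane-1,3-diol | C=C(CO)CO | starting material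
2 | 2-methylene-1,3-bis(tert-butyldimethylsilyloxy)propane | C=C(CO[Si](C)(C)C(C)(C)C)CO[Si](C)(C)C(C)(C)C | intermediate
3 | 3-(tert-butyldimethylsilyloxy)-2-[(tert-butyldimethylsilyloxy)methyl]allyllithium, siloxy group cis to CH2Li | [Li]C/C(CO[Si](C)(C)C(C)(C)C)=C\O[Si](C)(C)C(C)(C)C | intermediate
4 | 2-[(2E)-3-(tert-butyldimethylsilyloxy)-2-[(tert-butyldimethylsilyloxy)methyl]prop-2-en-1-yl]-4,4,5,5-tetramethyl-1,3,2-dioxaborolane | CC1(C)OB(C/C(CO[Si](C)(C)C(C)(C)C)=C\O[Si](C)(C)C(C)(C)C)OC1(C)C | intermediate
5 | 5-bromo-2-fluorobenzaldehyde | O=Cc1cc(Br)ccc1F | starting material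
6 | 5-(1-ethoxyvinyl)-2-fluorobenzaldehyde | CCOC(=C)c1ccc(F)c(C=O)c1 | intermediate
7 | 5-acetyl-2-fluorobenzaldehyde | CC(=O)c1ccc(F)c(C=O)c1 | intermediate
8 | pinacol borate of (1R,2R)-1-(5-acetyl-2-fluorophenyl)-2-(tert-butyldimethylsilyloxy)-3-[(tert-butyldimethylsilyloxy)methyl]but-3-en-1-ol | C=C(CO[Si](C)(C)C(C)(C)C)[C@@H](O[Si](C)(C)C(C)(C)C)[C@H](OB1OC(C)(C)C(C)(C)O1)c1cc(C(C)=O)ccc1F | intermediate
9 | potassium (1R,2R)-1-(5-acetyl-2-fluorophenyl)-2-(tert-butyldimethylsilyloxy)-3-[(tert-butyldimethylsilyloxy)methyl]but-3-en-1-olate | C=C(CO[Si](C)(C)C(C)(C)C)[C@@H](O[Si](C)(C)C(C)(C)C)[C@H]([O-])c1cc(C(C)=O)ccc1F.[K+] | intermediate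
10 | potassium (1R,2R)-1-(5-acetyl-2-fluorophenyl)-1-(tert-butyldimethylsilyloxy)-3-[(tert-butyldimethylsilyloxy)methyl]but-3-en-2-olate | C=C(CO[Si](C)(C)C(C)(C)C)[C@@H]([O-])[C@H](O[Si](C)(C)C(C)(C)C)c1cc(C(C)=O)ccc1F.[K+] | intermediate
11 | 1-[(2R,3R)-3-(tert-butyldimethylsilyloxy)-2-[3-(tert-butyldimethylsilyloxy)prop-1-en-2-yl]-2,3-dihydro-1-benzofuran-5-yl]ethanone | C=C(CO[Si](C)(C)C(C)(C)C)[C@H]1Oc2ccc(C(C)=O)cc2[C@H]1O[Si](C)(C)C(C)(C)C | intermediate
12 | 1-[(2R,3R)-3-hydroxy-2-(3-hydroxyprop-1-en-2-yl)-2,3-dihydro-1-benzofuran-5-yl]ethanone | C=C(CO)[C@H]1Oc2ccc(C(C)=O)cc2[C@H]1O | intermediate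
13 | 1-[(2R,3R)-2-[3-(tert-butyldimethylsilyloxy)prop-1-en-2-yl]-3-hydroxy-2,3-dihydro-1-benzofuran-5-yl]ethanone | C=C(CO[Si](C)(C)C(C)(C)C)[C@H]1Oc2ccc(C(C)=O)cc2[C@H]1O | intermediate
14 | (2R,3R)-5-acetyl-2-[3-(tert-butyldimethylsilyloxy)prop-1-en-2-yl]-2,3-dihydro-1-benzofuran-3-yl 3-methylbutanoate | C=C(CO[Si](C)(C)C(C)(C)C)[C@H]1Oc2ccc(C(C)=O)cc2[C@H]1OC(=O)CC(C)C | intermediate
15 | (2R,3R)-2-[3-(tert-butyldimethylsilyloxy)prop-1-en-2-yl]-5-[(1R)-1-hydroxyethyl]-2,3-dihydro-1-benzofuran-3-yl 3-methylbutanoate | C=C(CO[Si](C)(C)C(C)(C)C)[C@H]1Oc2ccc([C@@H](C)O)cc2[C@H]1OC(=O)CC(C)C | intermediate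
16 | (R)-2-methylbutanoic acid | CC[C@@H](C)C(=O)O | starting material
17 | (1R)-1-[(2R,3R)-2-[3-(tert-butyldimethylsilyloxy)prop-1-en-2-yl]-3-(3-methylbutanoyloxy)-2,3-dihydro-1-benzofuran-5-yl]ethyl (2R)-2-methylbutanoate | C=C(CO[Si](C)(C)C(C)(C)C)[C@H]1Oc2ccc([C@@H](C)OC(=O)[C@H](C)CC)cc2[C@H]1OC(=O)CC(C)C | intermediate
18 | (1R)-1-[(2R,3R)-2-(3-hydroxyprop-1-en-2-yl)-3-(3-methylbutanoyloxy)-2,3-dihydro-1-benzofuran-5-yl]ethyl (2R)-2-methylbutanoate | C=C(CO)[C@H]1Oc2ccc([C@@H](C)OC(=O)[C@H](C)CC)cc2[C@H]1OC(=O)CC(C)C | intermediate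
19 | (1R)-1-[(2R,3R)-3-(3-methylbutanoyloxy)-2-(3-oxoprop-1-en-2-yl)-2,3-dihydro-1-benzofuran-5-yl]ethyl (2R)-2-methylbutanoate | C=C(C=O)[C@H]1Oc2ccc([C@@H](C)OC(=O)[C@H](C)CC)cc2[C@H]1OC(=O)CC(C)C | target

**Count**
Total steps: 11. Longest linear sequence: 10 (steps 1, 2, 4 to 11).

**Steps most likely to fail**

1. Step 4 (proposed new method). After the allyl transfer the silyl group may move from O1 to the C3 oxygen too slowly, so that the base instead enolises the methyl ketone and aldol or intermolecular substitution products form. The fallback uses known chemistry and sets out from 7 and 4. The (S)-TRIP allylboration is run alone and worked up with water to isolate (1R,2R)-1-(5-acetyl-2-fluorophenyl)-2-(tert-butyldimethylsilyloxy)-3-[(tert-butyldimethylsilyloxy)methyl]but-3-en-1-ol F1. TBAF in THF removes both silyl groups to give 1-[3-[(1R,2R)-1,2-dihydroxy-3-(hydroxymethyl)but-3-en-1-yl]-4-fluorophenyl]ethanone F2. K2CO3 in DMF at 50 °C then closes the ring by intramolecular SNAr, in which only the C2 oxygen can form a five-membered ring. The fallback comes back to the route at 12.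

2. Step 2. Silicon may migrate from oxygen to the lithiated carbon (retro-Brook shift), or the cis geometry may be lost before the boron electrophile arrives. The fallback sets out from 1. MOMCl and iPr2NEt give 2-methylene-1,3-bis(methoxymethoxy)propane F3, whose acetal oxygen chelates lithium strongly and cannot migrate. The same lithiation–borylation gives 2-[(2E)-3-(methoxymethoxy)-2-[(methoxymethoxy)methyl]prop-2-en-1-yl]-4,4,5,5-tetramethyl-1,3,2-dioxaborolane F4. (S)-TRIP allylboration of 7 gives (1R,2R)-1-(5-acetyl-2-fluorophenyl)-2-(methoxymethoxy)-3-[(methoxymethoxy)methyl]but-3-en-1-ol F5. HCl in MeOH removes both acetals to give the triol F2 of the first fallback, and K2CO3 in DMF brings it back to the route at 12.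

3. Step 11. The heterogeneous oxidation may be slow, and the 2-substituted acrolein may polymerise or add nucleophiles on long contact with the oxidant. The fallback sets out from 18. Appel bromination (CBr4, PPh3, CH2Cl2, 0 °C) gives (1R)-1-[(2R,3R)-2-(3-bromoprop-1-en-2-yl)-3-(3-methylbutanoyloxy)-2,3-dihydro-1-benzofuran-5-yl]ethyl (2R)-2-methylbutanoate F6. N-Methylmorpholine N-oxide in MeCN (a Kornblum-type halide oxidation) then gives the enal, and the fallback comes back to the route at 19.

**Further compounds**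
F1 | step 4 | (1R,2R)-1-(5-acetyl-2-fluorophenyl)-2-(tert-butyldimethylsilyloxy)-3-[(tert-butyldimethylsilyloxy)methyl]but-3-en-1-ol | C=C(CO[Si](C)(C)C(C)(C)C)[C@@H](O[Si](C)(C)C(C)(C)C)[C@H](O)c1cc(C(C)=O)ccc1F
F2 | step 4 | 1-[3-[(1R,2R)-1,2-dihydroxy-3-(hydroxymethyl)but-3-en-1-yl]-4-fluorophenyl]ethanone | C=C(CO)[C@@H](O)[C@H](O)c1cc(C(C)=O)ccc1F
F3 | step 2 | 2-methylene-1,3-bis(methoxymethoxy)propane | C=C(COCOC)COCOC
F4 | step 2 | 2-[(2E)-3-(methoxymethoxy)-2-[(methoxymethoxy)methyl]prop-2-en-1-yl]-4,4,5,5-tetramethyl-1,3,2-dioxaborolane | CC1(C)OB(C/C(COCOC)=C\OCOC)OC1(C)C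
F5 | step 2 | (1R,2R)-1-(5-acetyl-2-fluorophenyl)-2-(methoxymethoxy)-3-[(methoxymethoxy)methyl]but-3-en-1-ol | C=C(COCOC)[C@@H](OCOC)[C@H](O)c1cc(C(C)=O)ccc1F
F6 | step 11 | (1R)-1-[(2R,3R)-2-(3-bromoprop-1-en-2-yl)-3-(3-methylbutanoyloxy)-2,3-dihydro-1-benzofuran-5-yl]ethyl (2R)-2-methylbutanoate | C=C(CBr)[C@H]1Oc2ccc([C@@H](C)OC(=O)[C@H](C)CC)cc2[C@H]1OC(=O)CC(C)C
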